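**Conventions and assumption.** Locants follow labdane numbering of the target (decalin C1–C10; C17 = methyl on C8; C18 = 4α-methyl; C19 = 4β carbon; C20 = methyl on C10; side chain C11, C12; butenolide C13–C16). α is the face opposite the C10 methyl, β the same face. "Hexanorlabdane" means 11,12,13,14,15,16-hexanorlabdane, the C14 decalin core. Assumption: (S)-Wieland–Miescher ketone, 4-bromofuran-2(5H)-one and tributyl(vinyl)stannane are taken as inexpensive catalogue compounds.

**Retrosynthetic overview**
1. Target 16 ⇒ C9–C11 cut: B-alkyl Suzuki coupling of triol enol triflate 11 with the 9-BBN adduct of 4-vinylbutenolide 14.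
2. Key step: the C2–O and C6–O bonds (with C5–H, three stereocentres) are made in one flask from bis(enol triflate) triene 6 by hydroboration–elimination–rehydroboration and oxidation.
3. 6 ⇒ diketo ester 5 ⇒ enone ester 3: both methyls (C17, C18) by one-pot dianion methylation; C19 comes from the ester.
4. 3 ⇒ (S)-Wieland–Miescher ketone 1 by α-iodination and methoxycarbonylation.
5. No ring is formed in the route: rings A and B arrive in 1, the butenolide ring in 12.

**Step 1**
Reactants: 1 (S)-Wieland–Miescher ketone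
Product: 2 (8aS)-5-iodo-8a-methyl-3,4,8,8a-tetrahydronaphthalene-1,6(2H,7H)-dione
Conditions: I2 (0.6 equiv), PhI(O2CCF3)2 (0.6 equiv), pyridine, CH2Cl2, 0 °C → rt, dark
Reagents that add atoms: iodine, II
Why: Johnson-type α-iodination of a β,β-disubstituted enone (electrophilic iodine, pyridine-mediated addition–elimination) takes place only at the enone α-carbon C4 and leaves the C10 stereocentre untouched.

**Step 2**
Reactants: 2 iodoenone
Product: 3 methyl (4aS)-4a-methyl-2,5-dioxo-2,3,4,4a,5,6,7,8-octahydronaphthalene-1-carboxylate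
Conditions: Pd(OAc)2 (5 mol %), PPh3 (10 mol %), CO (1 atm), MeOH, Et3N, DMF, 50 °C
Reagents that add atoms: carbon monoxide, [C-]#[O+]; methanol, CO
Why: Palladium-catalysed alkoxycarbonylation (oxidative addition of zerovalent palladium to the α-iodoenone, CO insertion, methanolysis) installs the future C19 carbon as the vinylogous β-keto ester.

**Step 3**
Reactants: 3 enone ester
Product: 5 methyl 3,9-dioxo-hexanorlabd-5-en-19-oate (C8 epimers), via C8-methylated enone ester 4 (not isolated)
Conditions: NaH (1.05 equiv), THF, 0 °C; LiN(i-Pr)2 (1.1 equiv), −78 °C; MeI (1.05 equiv), −78 → −30 °C; then MeI (5 equiv), DMPU, −30 °C → rt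
Reagents that add atoms: iodomethane, CI
Why: Weiler-type dianion alkylation: NaH forms the stabilised extended dienolate of ring A, LiN(i-Pr)2 then forms the far more nucleophilic C9-ketone enolate, which takes the first MeI at C8 (configuration irrelevant, C8 later becomes sp2); the dienolate then undergoes deconjugative α-methylation at C4 from the α-face, anti to the axial C10 methyl, giving 4α-Me/4β-CO2Me and moving the alkene to C5=C6.

**Step 4**
Reactants: 5 diketo ester
Product: 6 methyl 3,9-bis(trifluoromethylsulfonyloxy)-hexanorlabda-2,5,8-trien-19-oate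
Conditions: KN(SiMe3)2 (2.4 equiv), THF, −78 → 0 °C; PhNTf2 (2.3 equiv), −78 °C → rt
Reagents that add atoms: N-phenylbis(trifluoromethanesulfonimide), O=S(=O)(N(c1ccccc1)S(=O)(=O)C(F)(F)F)C(F)(F)F
Why: Enol triflate formation is regiospecific because each ketone can enolise on one side only (C4 and C10 are quaternary), giving the C2=C3 and C8=C9 triflates and converging the C8 epimers.

**Step 5**
Reactants: 6 bis(enol triflate)
Product: 10 methyl 2α,6α-dihydroxy-9-(trifluoromethylsulfonyloxy)-hexanorlabd-8-en-19-oate, via boryl triflate adduct 7 (not isolated), via diene triflate 8 (not isolated), via bisborane 9 (not isolated)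
Conditions: BH3·SMe2 (6 equiv), CH2Cl2, 0 °C → 25 °C, 16 h; then 3 M NaOH, 30% H2O2, THF, 0 °C
Reagents that add atoms: hydrogen peroxide, OO
Why: Proposed new method: hydroboration–elimination–rehydroboration of an enol triflate as a one-flask reductive 1,2-oxygen transposition. BH3 adds syn to the trisubstituted C2=C3(OTf) with boron on the less substituted C2 (β to oxygen). The β-boryl triflate 7 loses triflate by boron-assisted β-elimination, as β-halo- and β-acyloxyboranes do, the adjacent ester disfavouring cationic rearrangement at C3/C4, to give alkene 8. Alkene 8 is rehydroborated at C2 (C3 is neopentylic) from the α-face, and C5=C6 is hydroborated at C6 from the α-face because the β-face is blocked by the axial C10 methyl and the 4β-ester; this sets 5α-H (trans-decalin) and 6α-B. The tetrasubstituted, electron-poor C8=C9 triflate and the hindered ester do not react, and oxidation with retention gives the 2α,6α-diol (a minor 3-ol regioisomer is removed by chromatography). Closest known reactions: hydroboration–elimination–rehydroboration of enol acetates, vinyl halides and enamines, and the α-face hydroboration of 4,4-disubstituted 5-ene decalins.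

**Step 6**
Reactants: 10 diol ester
Product: 11 2α,6α,19-trihydroxy-hexanorlabd-8-en-9-yl trifluoromethanesulfonate
Conditions: i-Bu2AlH (6 equiv), CH2Cl2, −78 → 0 °C; aq. potassium sodium tartrate work-up
Reagents that add atoms: none
Why: Hydride reduction of the hindered axial ester to the primary alcohol C19 with i-Bu2AlH, which tolerates the enol triflate; no stereocentre is touched.

**Step 7**
Reactants: 12 4-bromofuran-2(5H)-one; 13 tributyl(vinyl)stannane
Product: 14 4-vinylfuran-2(5H)-one
Conditions: Pd(PPh3)4 (3 mol %), toluene, BHT (trace), 80 °C; use fresh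
Reagents that add atoms: none
Why: Stille coupling of the activated β-bromobutenolide (a vinylogous acyl bromide) with the vinylstannane is fast and needs no base, which spares the lactone.

**Step 8**
Reactants: 11 triol enol triflate; 14 4-vinylfuran-2(5H)-one
Product: 16 2α,6α,19-trihydroxylabda-8,13-dien-15,16-olide (target), via alkylborane 15 (not isolated)
Conditions: 14 (2 equiv), 9-BBN dimer (1.0 equiv B–H per 14), THF, 0 °C → rt; then 11, Pd(dppf)Cl2 (10 mol %), AsPh3 (10 mol %), Cs2CO3 (3 equiv), DMF/THF/H2O, 50 °C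
Reagents that add atoms: none
Why: Anti-Markovnikov hydroboration of the terminal vinyl group followed by B-alkyl Suzuki–Miyaura coupling with the tetrasubstituted enol triflate forms C9–C11 and fixes the alkene at C8=C9; the free hydroxyls and the butenolide tolerate the mild aqueous base, and no stereocentre is affected.

**Compound list**
1 | (S)-Wieland–Miescher ketone, (8aS)-8a-methyl-3,4,8,8a-tetrahydronaphthalene-1,6(2H,7H)-dione | C1C(=O)[C@@]2(C)CCC(=O)C=C2CC1 | starting material
2 | (8aS)-5-iodo-8a-methyl-3,4,8,8a-tetrahydronaphthalene-1,6(2H,7H)-dione (4-iodo enone) | C1C(=O)[C@@]2(C)CCC(=O)C(I)=C2CC1 | intermediate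
3 | methyl (4aS)-4a-methyl-2,5-dioxo-2,3,4,4a,5,6,7,8-octahydronaphthalene-1-carboxylate (enone ester) | C1C(=O)[C@@]2(C)CCC(=O)C(C(=O)OC)=C2CC1 | intermediate
4 | methyl (4aS)-4a,6-dimethyl-2,5-dioxo-2,3,4,4a,5,6,7,8-octahydronaphthalene-1-carboxylate (C8-methylated enone ester, C8 epimers, present as its dienolate) | CC1C(=O)[C@@]2(C)CCC(=O)C(C(=O)OC)=C2CC1 | intermediate (not isolated)
5 | methyl 3,9-dioxo-hexanorlabd-5-en-19-oate (4α-Me, 4β-CO2Me, 10β-Me; C8 epimers) | CC1C(=O)[C@@]2(C)CCC(=O)[C@](C)(C(=O)OC)C2=CC1 | intermediate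
6 | methyl 3,9-bis(trifluoromethylsulfonyloxy)-hexanorlabda-2,5,8-trien-19-oate | CC1=C(OS(=O)(=O)C(F)(F)F)[C@@]2(C)CC=C(OS(=O)(=O)C(F)(F)F)[C@](C)(C(=O)OC)C2=CC1 | intermediate
7 | methyl 2α-boryl-3β,9-bis(trifluoromethylsulfonyloxy)-hexanorlabda-5,8-dien-19-oate (boryl drawn as BH2) | CC1=C(OS(=O)(=O)C(F)(F)F)[C@@]2(C)C[C@@H](B)[C@H](OS(=O)(=O)C(F)(F)F)[C@](C)(C(=O)OC)C2=CC1 | intermediate (not isolated)
8 | methyl 9-(trifluoromethylsulfonyloxy)-hexanorlabda-2,5,8-trien-19-oate | CC1=C(OS(=O)(=O)C(F)(F)F)[C@@]2(C)CC=C[C@](C)(C(=O)OC)C2=CC1 | intermediate (not isolated)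
9 | methyl 2α,6α-bis(boryl)-9-(trifluoromethylsulfonyloxy)-hexanorlabd-8-en-19-oate (5α-H; boryl drawn as BH2) | CC1=C(OS(=O)(=O)C(F)(F)F)[C@@]2(C)C[C@@H](B)C[C@](C)(C(=O)OC)[C@@H]2[C@@H](B)C1 | intermediate (not isolated)
10 | methyl 2α,6α-dihydroxy-9-(trifluoromethylsulfonyloxy)-hexanorlabd-8-en-19-oate (5α-H) | CC1=C(OS(=O)(=O)C(F)(F)F)[C@@]2(C)C[C@@H](O)C[C@](C)(C(=O)OC)[C@@H]2[C@@H](O)C1 | intermediate
11 | 2α,6α,19-trihydroxy-hexanorlabd-8-en-9-yl trifluoromethanesulfonate | CC1=C(OS(=O)(=O)C(F)(F)F)[C@@]2(C)C[C@@H](O)C[C@](C)(CO)[C@@H]2[C@@H](O)C1 | intermediate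
12 | 4-bromofuran-2(5H)-one | BrC1=CC(=O)OC1 | starting material
13 | tributyl(vinyl)stannane | C=C[Sn](CCCC)(CCCC)CCCC | starting material
14 | 4-vinylfuran-2(5H)-one | C=CC1=CC(=O)OC1 | intermediate
15 | 4-[2-(9-borabicyclo[3.3.1]nonan-9-yl)ethyl]furan-2(5H)-one | O=C1OCC(CCB2C3CCCC2CCC3)=C1 | intermediate (not isolated)
16 | 2α,6α,19-trihydroxylabda-8,13-dien-15,16-olide; 4-{2-[(4S,4aR,5S,7R,8aS)-4,7-dihydroxy-5-(hydroxymethyl)-2,5,8a-trimethyl-3,4,4a,5,6,7,8,8a-octahydronaphthalen-1-yl]ethyl}furan-2(5H)-one | CC1=C(CCC2=CC(=O)OC2)[C@@]2(C)C[C@@H](O)C[C@](C)(CO)[C@@H]2[C@@H](O)C1 | target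

**Totals.** Total step count: 8. Longest linear sequence: 7 (steps 1–6 and 8).

**Steps most likely to fail, with fallbacks**

Step 5 (proposed new cascade). The enol triflate may hydroborate sluggishly, the β-boryl triflate may rearrange instead of eliminating, or rehydroboration with BH3 may give too much 3-ol. The fallback uses known chemistry and sets out from 5. Kinetic mono-enolisation of the C3 ketone (KN(SiMe3)2, 1.05 equiv, THF, −78 °C; the tertiary C8–H next to the C9 ketone is removed much more slowly) and PhNTf2 give the C3 mono-enol triflate F1. Cacchi reduction (Pd(OAc)2, PPh3, HCO2H, Bu3N, DMF, 60 °C) gives the 2,5-diene ketone F2. KN(SiMe3)2/PhNTf2 at 0 °C then gives diene triflate 8, this time isolated. Regioselective 9-BBN hydroboration of C2=C3, then BH3·THF for C5=C6 and NaBO3·4H2O oxidation, give 10, where the route is rejoined.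

Step 3 (one-pot dianion double methylation). Enolate equilibration may cause over- or under-methylation at C8, or the two methylations may not stay separate. The fallback sets out from 3 and uses a protecting group in place of the dianion. Selective ketalisation of the saturated C9 ketone (ethylene glycol, 2-ethyl-2-methyl-1,3-dioxolane, TsOH, rt) gives the C9 ethylene ketal F3. Deconjugative methylation (t-BuOK, MeI, t-BuOH) gives the 4α-methyl 5-ene keto ester ketal F4. KN(SiMe3)2/PhNTf2 gives the C3 enol triflate ketal F5, and Cacchi reduction gives the 2,5-diene ketal F6. Aqueous HCl in THF gives the C8-unsubstituted 2,5-diene ketone F7, whose only enolisable position is C8; LiN(i-Pr)2/MeI converts it into the 2,5-diene ketone F2. From F2 the sequence continues as in the fallback above and returns to the route at 8.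

Step 8 (B-alkyl Suzuki coupling on a very hindered triflate with a sensitive vinylbutenolide-derived borane). Compound 14 may polymerise or hydroborate unselectively, or transmetalation to the hindered palladium centre may be slow. The fallback sets out from 11 and moves the boron to the decalin, so that the C12–C13 bond is formed instead. Stille coupling with 13 (Pd(PPh3)4, LiCl, THF, 65 °C) gives the 9-vinyl diene triol F8. Excess 9-BBN adds only to the terminal vinyl group and gives the decalin alkylborane F9 (not isolated). B-alkyl Suzuki coupling with 4-bromofuran-2(5H)-one 12 (Pd(dppf)Cl2, AsPh3, Cs2CO3, DMF/H2O, rt), the standard electrophile for butenolide installation, gives 16 directly.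

**Further compounds**
F1 | step 5 | methyl 9-oxo-3-(trifluoromethylsulfonyloxy)-hexanorlabda-2,5-dien-19-oate (C8 epimers) | CC1C(=O)[C@@]2(C)CC=C(OS(=O)(=O)C(F)(F)F)[C@](C)(C(=O)OC)C2=CC1
F2 | step 5 | methyl 9-oxo-hexanorlabda-2,5-dien-19-oate (C8 epimers) | CC1C(=O)[C@@]2(C)CC=C[C@](C)(C(=O)OC)C2=CC1
F3 | step 3 | C9 ethylene ketal of enone ester 3 | C1C2(OCCO2)[C@@]3(C)CCC(=O)C(C(=O)OC)=C3CC1
F4 | step 3 | C9 ethylene ketal of the 4α-methyl-4β-methoxycarbonyl-3-oxo-5-ene (no C8 methyl) | C1C2(OCCO2)[C@@]3(C)CCC(=O)[C@](C)(C(=O)OC)C3=CC1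
F5 | step 3 | C3 enol triflate of F4 (2,5-diene, C9 ketal) | C1C2(OCCO2)[C@@]3(C)CC=C(OS(=O)(=O)C(F)(F)F)[C@](C)(C(=O)OC)C3=CC1
F6 | step 3 | 2,5-diene ester C9 ethylene ketal (no C8 methyl) | C1C2(OCCO2)[C@@]3(C)CC=C[C@](C)(C(=O)OC)C3=CC1
F7 | step 3 | 2,5-diene 9-ketone ester without the C8 methyl | C1C(=O)[C@@]2(C)CC=C[C@](C)(C(=O)OC)C2=CC1
F8 | step 8 | 9-vinyl-hexanorlabd-8-ene-2α,6α,19-triol | CC1=C(C=C)[C@@]2(C)C[C@@H](O)C[C@](C)(CO)[C@@H]2[C@@H](O)C1
F9 | step 8 | 9-[2-(9-borabicyclo[3.3.1]nonan-9-yl)ethyl]-hexanorlabd-8-ene-2α,6α,19-triol (drawn with free hydroxyls) | CC1=C(CCB3C4CCCC3CCC4)[C@@]2(C)C[C@@H](O)C[C@](C)(CO)[C@@H]2[C@@H](O)C1
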